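The earlier runs and the new flask stem from a simulated flask with constants of no real substance; noise was put on by code.

Start from the constants of the recipes: left-handed substrate, right-handed substrate, free catalyst, added ligand and temperature stand the same in the asked flasks, and partner moves.

common to all: left-handed substrate 0.10 M; right-handed substrate 0.10 M; free catalyst 0.50 mM; added ligand 0.39 mM

| flask | partner | temperature | remark | time |
|---|---|---|---|---|
| birch | 0.012 M | 10 °C | run made earlier |  |
| ash | 0.16 M | 25 °C | run made earlier |  |
| west | 0.0150 M | 25 °C |  | 8.0 h |
| north-east | 0.0400 M | 25 °C |  | 8.0 h |
| south-west | 0.0600 M | 25 °C |  | 8.0 h |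
| south-east | 0.200 M | 25 °C |  | 8.0 h |
| east | 0.100 M | 25 °C |  | 8.0 h |

| run | time / h | left-handed product / % |
|---|---|---|
| birch | 1.00 | 3 |
| birch | 3.00 | 0 |
| birch | 5.00 | 7 |
| birch | 8.00 | 2 |
| birch | 12.0 | 4 |
| ash | 1.00 | 18 |
| ash | 2.50 | 30 |
| ash | 3.00 | 33 |
| ash | 5.00 | 39 |
| ash | 6.00 | 38 |

(each reading ± 2 percentage points)

* all flasks from highest to lowest amount of left-handed product, in percent of the left-handed substrate and right-handed substrate together charged, at 8.0 h (west / north-east / south-west / south-east / east)
* the same order at 2.5 d (west / north-east / south-west / south-east / east)
* the amount of left-handed product, in percent of the left-handed substrate and right-handed substrate together charged of the flask you put first, at 8.0 h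
* the amount of left-handed product, in percent of the left-handed substrate and right-handed substrate together charged of the flask you put last, at 8.0 h

- free catalyst is single-handed; left-handed substrate and right-handed substrate are mirror images of each other, charged as a racemate, each of them at the stated concentration

First, what can partner pay for? Count turnovers, assuming one partner per turnover, and put partner on the scale of the readings: its worth is its charge as a fraction of both substrates together. Ash has a worth of 0.800 and reads 39 % at 5.00 h, then 38 % at 6.00 h. Define the catch, left-handed product made per partner charged, both as fractions of the substrates together, and read it from ash: 0.488. Birch, colder and worth 0.0600, reads from 0 % to 7 %, which adds little at a scatter of 2 percentage points.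

Second, does left-handed substrate cap the biggest charge? It is half of the charge. South-east has a worth of 1.00, so my own reckoning gives it 48.8 %, just under that cap.

Third, is the time long enough? The last two readings of ash lie within the scatter of each other, and both were taken earlier than 8.0 h. That is a reading, not proof of a plateau; still, I take it as one and rank the flasks by worth at both times. West, worth 0.0750, comes to 3.66 %.

The forecast says south-east > east > south-west > north-east > west at 8.0 h and south-east > east > south-west > north-east > west at 2.5 d, with 45 % first and 3.7 % last: “Yield therefore rises with partner”. My order is the same; for south-east my figure stands above its 45 %.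

The flasks give south-east > east > south-west > north-east > west at 8.0 h and south-east > east > south-west > north-east > west at 2.5 d, with 44.6 % first and 4.77 % last.

    partner + free catalyst + left-handed substrate → free catalyst + left-handed product (k = 3.20 L² mol⁻² s⁻¹, Ea = 36.0 kJ mol⁻¹)
    partner + free catalyst + right-handed substrate → free catalyst + right-handed product (k = 1.57 L² mol⁻² s⁻¹, Ea = 50.0 kJ mol⁻¹)
    free catalyst + added ligand ⇌ idle complex, settled at all times (K = 1280 L mol⁻¹, ΔH = −33.0 kJ mol⁻¹)
    free catalyst → spent catalyst (k = 1.29 × 10⁻⁵ s⁻¹, Ea = 94.0 kJ mol⁻¹)
    partner ⇌ dormant form (K = 26.0, k = 5.27 × 10⁻⁶ s⁻¹, Ea = 109 kJ mol⁻¹, ΔH = −33.0 kJ mol⁻¹)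
    (constants at 25 °C)

South-east pays a catch of 0.446 at 8.0 h, lower than the reading from ash, and it is not level, for it stands at 48.1 % at 2.5 d. It keeps 17 % of its partner at 8.00 h, and it falls short partly because partner runs down and partly because the path to right-handed product spends partner too: south-east makes 49.9 % without that depletion and 48.3 % without that path, against 44.6 %. West pays a catch of 0.636, higher than the reading from ash, with partner, its limiting reagent, down to 1.3 % of its charge at 8.00 h. Carry west's catch to the neighbour of west charged with 0.060 M of partner. Its worth of 0.300 gives 19.1 %, and that flask stands at 18.1 %.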